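**Retrosynthetic overview**

1. The target is 7-O-methylagathisflavone: a genkwanin half (OMe at C7) joined through C6 to C8'' of an apigenin half. The only skeletal disconnection is the C6–C8'' biaryl bond, which leads back to the two commercial flavones; all six rings are bought and none is formed in the route.
2. Enabling feature: both bond termini are CH carbons of phloroglucinol-type A rings. C8'' lies between O7'' and the pyranone oxygen O1'' and is the most nucleophilic CH of a 5,7-dialkoxyflavone. C6 is the only unsubstituted carbon ortho to the chelated C5–OH, since the other ortho carbon, C4a, is the ring fusion.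
3. This allows a net dehydrogenative cross-coupling in one pot: C–H plumbation at C8'' of fully benzylated apigenin, then inner-sphere aryl transfer from lead to C6 of 4'-O-benzylgenkwanin through its O5–Pb bond.
4. Benzyl protects every oxygen that ends as OH except O5, which stays free as the directing phenol; the C7 OMe comes with genkwanin. Order: two etherifications, the coupling, one global hydrogenolysis.

Key step: step 3

Remark: the C6–C8'' axis carries four ortho oxygen substituents and is a stereogenic axis that the target structure leaves undefined; the route aims at the racemate.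

**Step 1**
Reactants: 1 apigenin (5,7-dihydroxy-2-(4-hydroxyphenyl)-4H-chromen-4-one)
Product: 2 5,7-bis(benzyloxy)-2-[4-(benzyloxy)phenyl]-4H-chromen-4-one (5,7,4'-tri-O-benzylapigenin)
Conditions: BnBr (4 equiv), Cs2CO3, Bu4NI (cat.), DMF, 80 °C
Reagents that add atoms: benzyl bromide, BrCc1ccccc1
Why: Williamson ether synthesis: the acidic 7- and 4'-phenols should alkylate first and the hydrogen-bonded 5-OH should follow under the caesium base, iodide catalysis and heat, so that no free phenol is left to bind or reduce the lead reagent in step 3.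

**Step 2**
Reactants: 3 genkwanin (5-hydroxy-2-(4-hydroxyphenyl)-7-methoxy-4H-chromen-4-one)
Product: 4 2-[4-(benzyloxy)phenyl]-5-hydroxy-7-methoxy-4H-chromen-4-one (4'-O-benzylgenkwanin)
Conditions: BnBr (1.1 equiv), K2CO3, acetone, reflux
Reagents that add atoms: benzyl bromide, BrCc1ccccc1
Why: Chemoselective Williamson ether synthesis: with K2CO3 in acetone only the 4'-phenol should be alkylated, because the 5-OH is held in a hydrogen bond to the C4 carbonyl and stays free as the directing group of step 3.

**Step 3**
Reactants: 2 5,7-bis(benzyloxy)-2-[4-(benzyloxy)phenyl]-4H-chromen-4-one; 4 2-[4-(benzyloxy)phenyl]-5-hydroxy-7-methoxy-4H-chromen-4-one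
Product: 6 racemic 6-{5,7-bis(benzyloxy)-2-[4-(benzyloxy)phenyl]-4-oxo-4H-chromen-8-yl}-2-[4-(benzyloxy)phenyl]-5-hydroxy-7-methoxy-4H-chromen-4-one, via C8 aryllead triacetate 5 (not isolated)
Conditions: 2 (1.3 equiv), Pb(OAc)4 (1.2 equiv), Cl2CHCO2H, CHCl3, rt, dark; then pyridine (excess), 4 (1.0 equiv), CHCl3, 60 °C
Reagents that add atoms: none
Why: Proposed new method: electrophilic aromatic plumbation of the fully etherified ring A of 2 by Pb(OAc)4 should take place at C8, the CH between O7 and the ring oxygen that is the usual site of halogenation in 5,7-dialkoxyflavones, to give aryllead triacetate 5; after buffering with pyridine, the chelated C5 phenol of 4 should displace a carboxylate on tetravalent lead, and the aryl group should migrate from lead to the ortho carbon C6 by inner-sphere ligand coupling with loss of Pb(OAc)2, followed by tautomerisation of the dienone back to the phenol. The closest known reaction types are the direct plumbation of polyalkoxyarenes and the Pinhey arylation of phenols and of chelated enols such as 4-hydroxycoumarins with aryllead triacetates, which tolerates two ortho substituents on each partner; new here are a flavone as the arene that is plumbated, a hydrogen-bonded 5-hydroxyflavone as the phenol, and the telescoping of both events into a net dehydrogenative cross-coupling. No ring is closed. The only new stereogenic element is the biaryl axis with four ortho oxygen substituents, which is formed without control, so racemic 6 is expected. The step needs cross-coupling over homo-coupling and C8 on one partner with C6 on the other: the first is secured because only 2 (no free OH, most electron-rich CH) can be plumbated and only 4 (one free OH) can bind to lead, the second because C6 is the single unsubstituted carbon ortho to O5, while C4a is a ring-fusion carbon and the para carbon C8 cannot be reached from the O–Pb bond. Pb(OAc)4 is kept as the limiting reagent with respect to 2 so that none is left to oxidise the phenol of 4 by a Wessely-type acetoxylation.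

**Step 4**
Reactants: 6 racemic 6-{5,7-bis(benzyloxy)-2-[4-(benzyloxy)phenyl]-4-oxo-4H-chromen-8-yl}-2-[4-(benzyloxy)phenyl]-5-hydroxy-7-methoxy-4H-chromen-4-one
Product: 7 CNP0246647.0 (7-O-methylagathisflavone; 8-[5-hydroxy-2-(4-hydroxyphenyl)-7-methoxy-4-oxo-4H-chromen-6-yl]-5,7-dihydroxy-2-(4-hydroxyphenyl)-4H-chromen-4-one)
Conditions: H2 (1 atm), 10% Pd/C, THF–MeOH, rt
Reagents that add atoms: none
Why: Catalytic hydrogenolysis of the four aryl benzyl ethers over palladium on carbon should free the 4'-, 5''-, 7''- and 4'''-hydroxyls, while the aryl methyl ether at C7, the pyranone C2=C3 bonds and the biaryl bond should be inert under these mild conditions.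

**Compound list**

1 | apigenin (5,7-dihydroxy-2-(4-hydroxyphenyl)-4H-chromen-4-one) | O=c1cc(-c2ccc(O)cc2)oc2cc(O)cc(O)c12 | starting material
2 | 5,7-bis(benzyloxy)-2-[4-(benzyloxy)phenyl]-4H-chromen-4-one (5,7,4'-tri-O-benzylapigenin) | O=c1cc(-c2ccc(OCc3ccccc3)cc2)oc2cc(OCc3ccccc3)cc(OCc3ccccc3)c12 | intermediate
3 | genkwanin (5-hydroxy-2-(4-hydroxyphenyl)-7-methoxy-4H-chromen-4-one) | COc1cc(O)c2c(=O)cc(-c3ccc(O)cc3)oc2c1 | starting material
4 | 2-[4-(benzyloxy)phenyl]-5-hydroxy-7-methoxy-4H-chromen-4-one (4'-O-benzylgenkwanin) | COc1cc(O)c2c(=O)cc(-c3ccc(OCc4ccccc4)cc3)oc2c1 | intermediate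
5 | {5,7-bis(benzyloxy)-2-[4-(benzyloxy)phenyl]-4-oxo-4H-chromen-8-yl}lead triacetate (drawn as the triacetate; part of the carboxylate ligands may be dichloroacetate in the flask) | CC(=O)O[Pb](OC(C)=O)(OC(C)=O)c1c(OCc2ccccc2)cc(OCc2ccccc2)c2c(=O)cc(-c3ccc(OCc4ccccc4)cc3)oc12 | intermediate (not isolated)
6 | racemic 6-{5,7-bis(benzyloxy)-2-[4-(benzyloxy)phenyl]-4-oxo-4H-chromen-8-yl}-2-[4-(benzyloxy)phenyl]-5-hydroxy-7-methoxy-4H-chromen-4-one | COc1cc2oc(-c3ccc(OCc4ccccc4)cc3)cc(=O)c2c(O)c1-c1c(OCc2ccccc2)cc(OCc2ccccc2)c2c(=O)cc(-c3ccc(OCc4ccccc4)cc3)oc12 | intermediate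
7 | CNP0246647.0, 7-O-methylagathisflavone (8-[5-hydroxy-2-(4-hydroxyphenyl)-7-methoxy-4-oxo-4H-chromen-6-yl]-5,7-dihydroxy-2-(4-hydroxyphenyl)-4H-chromen-4-one), racemic about the biaryl axis | COc1cc2oc(-c3ccc(O)cc3)cc(=O)c2c(O)c1-c1c(O)cc(O)c2c(=O)cc(-c3ccc(O)cc3)oc12 | target

**Step count**

Total: 4 steps. Longest linear sequence: 3 steps (step 1 or step 2, then steps 3 and 4).

**Steps most likely to fail**

1. Step 3 (proposed new method). What may go wrong: plumbation of 2 may be sluggish or misdirected (attack at C6, C3 or ring B, or protodeplumbation in the acid). In the second stage, the phenol of 4 may be oxidised by tetravalent lead instead of undergoing ligand coupling, or the aryl group may be transferred to the ring-fusion carbon C4a. Fallback by known chemistry, setting out from 2 and 4 and coming back at 6: iodination of 2 with N-iodosuccinimide and CF3CO2H in CH2Cl2 should give 5,7-bis(benzyloxy)-2-[4-(benzyloxy)phenyl]-8-iodo-4H-chromen-4-one F1. Miyaura borylation of F1 (B2pin2, Pd(dppf)Cl2, KOAc, dioxane, 90 °C) should give 5,7-bis(benzyloxy)-2-[4-(benzyloxy)phenyl]-8-(4,4,5,5-tetramethyl-1,3,2-dioxaborolan-2-yl)-4H-chromen-4-one F2. Iodination of 4 ortho to the free 5-OH with BnMe3N·ICl2 and CaCO3 in CH2Cl2–MeOH should give 2-[4-(benzyloxy)phenyl]-5-hydroxy-6-iodo-7-methoxy-4H-chromen-4-one F3. Suzuki–Miyaura coupling of F2 with F3 (Pd(OAc)2, SPhos, K3PO4, toluene–H2O, 100 °C) should then give 6.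

2. Step 1. What may go wrong: alkylation of the hydrogen-bonded 5-OH may stay incomplete, or C-benzylation of ring A may set in under the forcing conditions. Fallback that changes the protecting-group plan, setting out from 1 and coming back at 7: mild benzylation of 1 (BnBr 2.2 equiv, K2CO3, acetone, reflux) should give 7-(benzyloxy)-2-[4-(benzyloxy)phenyl]-5-hydroxy-4H-chromen-4-one F4. Methylation of the chelated phenol with the smaller, more reactive Me2SO4 (K2CO3, acetone, reflux) should give 7-(benzyloxy)-2-[4-(benzyloxy)phenyl]-5-methoxy-4H-chromen-4-one F5. Under the conditions of step 3, F5 should be plumbated to {7-(benzyloxy)-2-[4-(benzyloxy)phenyl]-5-methoxy-4-oxo-4H-chromen-8-yl}lead triacetate F6 (not isolated) and coupled with 4 to 6-{7-(benzyloxy)-2-[4-(benzyloxy)phenyl]-5-methoxy-4-oxo-4H-chromen-8-yl}-2-[4-(benzyloxy)phenyl]-5-hydroxy-7-methoxy-4H-chromen-4-one F7. BCl3 with pentamethylbenzene in CH2Cl2 (−78 to 0 °C) should then cleave the three benzyl ethers and, by chelation to the C4'' carbonyl, the 5''-methyl ether, while the unchelated C7 OMe stays, to give 7.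

3. Step 4. What may go wrong: over-reduction of the pyranone C2=C3 bonds, or stalling of the hydrogenolysis through poor solubility of partly debenzylated material and the hindered 7''-ether. Fallback that replaces reduction by Lewis-acid dealkylation, setting out from 6 and coming back at 7: BCl3 with pentamethylbenzene as benzyl-cation scavenger in CH2Cl2 at −78 °C should remove the four benzyl groups without touching the unchelated aryl methyl ether; it makes no new compound (F0).

**Further compounds**

F1 | step 3 | 5,7-bis(benzyloxy)-2-[4-(benzyloxy)phenyl]-8-iodo-4H-chromen-4-one | O=c1cc(-c2ccc(OCc3ccccc3)cc2)oc2c(I)c(OCc3ccccc3)cc(OCc3ccccc3)c12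
F2 | step 3 | 5,7-bis(benzyloxy)-2-[4-(benzyloxy)phenyl]-8-(4,4,5,5-tetramethyl-1,3,2-dioxaborolan-2-yl)-4H-chromen-4-one | O=c1cc(-c2ccc(OCc3ccccc3)cc2)oc2c(B3OC(C)(C)C(C)(C)O3)c(OCc3ccccc3)cc(OCc3ccccc3)c12
F3 | step 3 | 2-[4-(benzyloxy)phenyl]-5-hydroxy-6-iodo-7-methoxy-4H-chromen-4-one | COc1cc2oc(-c3ccc(OCc4ccccc4)cc3)cc(=O)c2c(O)c1I
F4 | step 1 | 7-(benzyloxy)-2-[4-(benzyloxy)phenyl]-5-hydroxy-4H-chromen-4-one | O=c1cc(-c2ccc(OCc3ccccc3)cc2)oc2cc(OCc3ccccc3)cc(O)c12
F5 | step 1 | 7-(benzyloxy)-2-[4-(benzyloxy)phenyl]-5-methoxy-4H-chromen-4-one | COc1cc(OCc2ccccc2)cc2oc(-c3ccc(OCc4ccccc4)cc3)cc(=O)c12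
F6 | step 1 | {7-(benzyloxy)-2-[4-(benzyloxy)phenyl]-5-methoxy-4-oxo-4H-chromen-8-yl}lead triacetate (not isolated) | CC(=O)O[Pb](OC(C)=O)(OC(C)=O)c1c(OCc2ccccc2)cc(OC)c2c(=O)cc(-c3ccc(OCc4ccccc4)cc3)oc12
F7 | step 1 | 6-{7-(benzyloxy)-2-[4-(benzyloxy)phenyl]-5-methoxy-4-oxo-4H-chromen-8-yl}-2-[4-(benzyloxy)phenyl]-5-hydroxy-7-methoxy-4H-chromen-4-one | COc1cc2oc(-c3ccc(OCc4ccccc4)cc3)cc(=O)c2c(O)c1-c1c(OCc2ccccc2)cc(OC)c2c(=O)cc(-c3ccc(OCc4ccccc4)cc3)oc12
F0 | step 4 | none | none
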